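## Retrosynthetic overview

- Numbering used throughout: oxolane O1, C2 (aryl), C3 (bears C9, the CH2OAc carbon), C4 (carbinol, bears the benzylic carbon C7'), C5 (CH2).
- Enabling feature: ring O1 (through C2) and the hydroxyl oxygen on C4 both sit β to the exocyclic C9 on C3, and O1 and C4 are linked only by C5H2. With C9 raised to CHO, O1–C2 becomes an oxa-Michael bond and C3–C4 an aldol bond between an enal and an α-hydroxy ketone.
- C9 and C7' are cis on the oxolane. A temporary OH on C7' lets a lactol ring (C3–C9–O–C7'–C4) close to a cis-fused 3,7-dioxabicyclo[3.3.0]octane, and this ring selects the correct C4 epimer from reversible equilibria.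
- Ring order: the oxolane forms first (aldol closure) and the temporary lactol ring second, both in one operation. NaBH4 then opens the lactol, acetylation installs the target acetate and activates C7'–O, and one hydrogenolysis removes C7'–O and both benzyl ethers.
- Fragments: O-benzylconiferaldehyde, and a racemic 1-aryl-1,3-dihydroxyacetone made from O-benzylvanillin and 2-bromoallyl alcohol.

Key step: step 4

Assumption (chemistry): C7' in 6–13 and the lactol carbon C9 in 11 are carried as epimer mixtures and written without configuration, because both centres are destroyed before 14.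

## Route

Step 1
Reactants: 1 coniferaldehyde
Product: 2 O-benzylconiferaldehyde
Conditions: BnBr, K2CO3, DMF, rt
Reagents that add atoms: benzyl bromide BrCc1ccccc1
Why: Williamson ether synthesis (SN2 O-alkylation) of the acidic vinylogous phenol should leave the E-enal untouched and creates no stereocentre.

Step 2
Reactants: 3 2-bromoprop-2-en-1-ol; 4 O-benzylvanillin
Product: 6 rac-1-[4-(benzyloxy)-3-methoxyphenyl]-2-methylidenepropane-1,3-diol, via dilithiated allyl alcohol 5 (not isolated)
Conditions: 3, t-BuLi (3.1 equiv), Et2O, −78 to 0 °C; then 4, −78 °C to rt; H2O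
Reagents that add atoms: none
Why: Deprotonation and bromine–lithium exchange give the 2-lithioallyl alkoxide, which adds 1,2 to the aldehyde (organolithium carbonyl addition); the new carbinol centre C7' is deliberately racemic because it is erased in step 7.

Step 3
Reactants: 6 rac-1-[4-(benzyloxy)-3-methoxyphenyl]-2-methylidenepropane-1,3-diol
Product: 8 rac-1-[4-(benzyloxy)-3-methoxyphenyl]-1,3-dihydroxypropan-2-one, via secondary ozonide 7 (not isolated)
Conditions: O3, CH2Cl2, −78 °C (indicator end point); Me2S, −78 °C to rt
Reagents that add atoms: ozone [O-][O+]=O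
Why: Ozonolysis (Criegee mechanism) with reductive work-up should cleave the 1,1-disubstituted alkene faster than it attacks the arene or the benzyl ether and should deliver the α,α'-dihydroxy ketone under neutral conditions.

Step 4
Reactants: 2 O-benzylconiferaldehyde; 8 rac-1-[4-(benzyloxy)-3-methoxyphenyl]-1,3-dihydroxypropan-2-one
Product: 11 cis-fused bicyclic lactol (2S,3R,4S in oxolane numbering), via oxa-Michael adduct 9 (not isolated), via monocyclic aldol 10 (not isolated)
Conditions: 8 (1.5 equiv), (S)-2-[diphenyl(trimethylsilyloxy)methyl]pyrrolidine (20 mol %), PhCO2H (20 mol %), CHCl3 (1 M), rt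
Reagents that add atoms: none
Why: The amine turns 2 into its (E)-iminium ion, the primary hydroxyl of 8 adds reversibly to the β-carbon (oxa-Michael, O1–C2), the resulting enamine attacks the flanking ketone (aldol, C3–C4), and after hydrolysis the benzylic hydroxyl closes on the freed aldehyde, so 9 and 10 drain into lactol 11. The closest known reaction type is the amine-catalysed domino oxa-Michael/aldol/hemiacetalization of 1,3-dihydroxyacetone with enals, supported by the analogous thia-Michael/aldol route to tetrahydrothiophenes. The oxolane closes in the aldol event as a 5-(enolexo)-exo-trig cyclization, and the temporary ring closes by 5-exo-trig addition of oxygen to C=O. C2 is set by the catalyst, whose CPh2(OTMS) group covers the Re face of the β-carbon so that oxygen enters from the Si face; C3 is set because the same shielded enamine bonds on the face that carries the tether, which puts aryl and formyl trans; C4 is set by ring fusion, since both bond-forming steps are reversible and only the epimer with the C7' arm cis to the formyl group can form the cis-fused bicycle. The process is stereoconvergent because both enantiomers of 8 and both lactol anomers are productive, their two uncontrolled centres (C7', C9) being erased in steps 5 and 7. The step needs O- over C-nucleophilicity and the primary over the secondary hydroxyl as Michael donor; the weakly acidic buffer keeps 8 un-enolized, and the congested β-aryl iminium carbon discriminates against the hindered benzylic hydroxyl.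

Step 5
Reactants: 11 cis-fused bicyclic lactol
Product: 12 (2S,3R,4S)-triol
Conditions: NaBH4, MeOH–THF, 0 °C
Reagents that add atoms: none
Why: Borohydride reduction of the hydroxy-aldehyde tautomer of the lactol opens the temporary ring to the C9 primary alcohol, and the low temperature and fast reduction should outrun retro-aldol cleavage, so C2, C3 and C4 stay untouched.

Step 6
Reactants: 12 (2S,3R,4S)-triol
Product: 13 (2S,3R,4S)-diacetate
Conditions: Ac2O (3 equiv), pyridine, DMAP (5 mol %), CH2Cl2, 0 °C to rt
Reagents that add atoms: acetic anhydride CC(=O)OC(C)=O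
Why: DMAP-catalysed acylation should esterify the primary C9 and the secondary benzylic C7' hydroxyls while the tertiary C4 carbinol stays free for steric reasons, which installs the target acetate and a leaving group on C7' at once.

Step 7
Reactants: 13 (2S,3R,4S)-diacetate
Product: 14 olivil monoacetate
Conditions: H2 (1 atm), 10 % Pd/C, EtOAc, rt, stopped at full conversion
Reagents that add atoms: none
Why: Heterogeneous hydrogenolysis should cleave both O-benzyl ethers and the activated benzylic acetate at C7' (a far better leaving group than the ring alkoxide at C2), which turns C7' into CH2, removes the last temporary centre and leaves the C9 acetate and C2, C3, C4 unchanged.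

## Compound list

1 | coniferaldehyde, (E)-3-(4-hydroxy-3-methoxyphenyl)prop-2-enal | COc1cc(/C=C/C=O)ccc1O | starting material
2 | O-benzylconiferaldehyde, (E)-3-[4-(benzyloxy)-3-methoxyphenyl]prop-2-enal | COc1cc(/C=C/C=O)ccc1OCc1ccccc1 | intermediate
3 | 2-bromoprop-2-en-1-ol | OCC(Br)=C | starting material
4 | O-benzylvanillin, 4-(benzyloxy)-3-methoxybenzaldehyde | COc1cc(C=O)ccc1OCc1ccccc1 | starting material
5 | dilithiated allyl alcohol, lithium 2-lithioprop-2-en-1-olate | [Li]OCC([Li])=C | intermediate
6 | rac-1-[4-(benzyloxy)-3-methoxyphenyl]-2-methylidenepropane-1,3-diol | COc1cc(C(O)C(=C)CO)ccc1OCc1ccccc1 | intermediate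
7 | secondary ozonide (1,2,4-trioxolane) of 6 | COc1cc(C(O)C2(CO)OCOO2)ccc1OCc1ccccc1 | intermediate
8 | rac-1-[4-(benzyloxy)-3-methoxyphenyl]-1,3-dihydroxypropan-2-one | COc1cc(C(O)C(=O)CO)ccc1OCc1ccccc1 | intermediate
9 | oxa-Michael adduct, (3S)-3-aryl-3-(3-aryl-3-hydroxy-2-oxopropoxy)propanal, aryl = 4-(benzyloxy)-3-methoxyphenyl; present as its catalyst enamine, drawn catalyst-free | COc1cc(C(O)C(=O)CO[C@H](c2ccc(OCc3ccccc3)c(OC)c2)CC=O)ccc1OCc1ccccc1 | intermediate
10 | monocyclic aldol, (2S,3R,4S)-2-aryl-4-[aryl(hydroxy)methyl]-4-hydroxyoxolane-3-carbaldehyde; aryl trans to CHO, 4-OH trans to CHO | COc1cc(C(O)[C@@]2(O)CO[C@H](c3ccc(OCc4ccccc4)c(OC)c3)[C@H]2C=O)ccc1OCc1ccccc1 | intermediate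
11 | bicyclic lactol, cis-fused 2,6-bis[4-(benzyloxy)-3-methoxyphenyl]-3,7-dioxabicyclo[3.3.0]octane-1,4-diol; oxolane part 2S,3R,4S, epimer mixture at C7' and C9 | COc1cc(C3[C@@]2(O)CO[C@H](c4ccc(OCc5ccccc5)c(OC)c4)[C@H]2C(O)O3)ccc1OCc1ccccc1 | intermediate
12 | triol, (2S,3R,4S)-2-aryl-4-[aryl(hydroxy)methyl]-3-(hydroxymethyl)oxolan-4-ol | COc1cc(C(O)[C@@]2(O)CO[C@H](c3ccc(OCc4ccccc4)c(OC)c3)[C@H]2CO)ccc1OCc1ccccc1 | intermediate
13 | diacetate, (2S,3R,4S)-3-(acetoxymethyl)-4-[acetoxy(aryl)methyl]-2-aryloxolan-4-ol | COc1cc(C(OC(C)=O)[C@@]2(O)CO[C@H](c3ccc(OCc4ccccc4)c(OC)c3)[C@H]2COC(C)=O)ccc1OCc1ccccc1 | intermediate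
14 | olivil monoacetate, (2S,3R,4S) in the numbering above; 2-aryl trans to CH2OAc, 4-OH cis to 2-aryl, benzyl cis to CH2OAc | COc1cc(C[C@@]2(O)CO[C@H](c3ccc(O)c(OC)c3)[C@H]2COC(C)=O)ccc1O | target

## Step count and risks

Total step count: 7. Longest linear sequence: 6 (steps 2–7).

**Step 4.**
- What may go wrong: conjugate addition to the donor-substituted iminium ion may be sluggish. The benzylic hydroxyl may compete as the Michael donor. Ketone 8 may undergo a ketol shift to the conjugated aryl ketone. The open aldol may dehydrate before lactol closure.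
- Fallback (sets out from 2, returns at 14): the aryl group is no longer carried through the cascade but added afterwards by C–C bond formation. Enal 2 is submitted to the same amine catalysis with commercial 1,3-dihydroxyacetone dimer, for which donor regiochemistry and ketol shift do not arise, to give the des-aryl lactol F1. NaBH4 opens it to the des-aryl triol F2. Bu2SnO-catalysed tosylation (TsCl, Et3N) picks the primary hydroxyl of the 1,2-diol and gives the monotosylate F3, and K2CO3 in MeOH closes the spiro-epoxide F4. The aryl Grignard reagent F5, made from commercial 1-(benzyloxy)-4-bromo-2-methoxybenzene and Mg, opens F4 at its CH2 terminus under CuI catalysis to O,O'-dibenzylolivil F6. Acetylation of its only primary hydroxyl (Ac2O, pyridine, 0 °C) gives the 9-acetate F7, and plain O-debenzylation (H2, Pd/C) leads to 14.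

**Step 7.**
- What may go wrong: the ring C2–O1 benzylic bond may be over-reduced before the hindered benzylic acetate has been removed.
- Fallback (sets out from 13, returns at 14): deoxygenation is moved from the metal surface to quinone methide chemistry. Hydrogenolysis is stopped as soon as the two O-benzyl ethers are gone, at the bis-phenol diacetate F8. NaBH4 in THF–i-PrOH at 0 °C then lets the phenolate expel acetate to the p-quinone methide F9, which takes up hydride by 1,6-addition and gives 14. The ring oxygen cannot leave as an alkoxide under these conditions.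

**Step 3.**
- What may go wrong: the electron-rich arene or the benzylic carbinol may be over-oxidized. The allylic diol may fragment abnormally during ozonolysis. The product may undergo a ketol shift on isolation.
- Fallback (sets out from 4, returns at 8, bypassing steps 2 and 3): aldehyde 4 is treated with lithium 3-hydroxypyruvate and N-methylmorpholine in aqueous THF at rt. This is the tertiary-amine-mediated decarboxylative addition, the chemical mimic of the transketolase reaction, and it transfers the hydroxyacetyl unit directly. This fallback makes no compound outside the list (F0).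

## Further compounds

F1 | step 4 | des-aryl lactol | C1[C@@]2(O)CO[C@H](c3ccc(OCc4ccccc4)c(OC)c3)[C@H]2C(O)O1
F2 | step 4 | des-aryl triol | OC[C@@]1(O)CO[C@H](c2ccc(OCc3ccccc3)c(OC)c2)[C@H]1CO
F3 | step 4 | monotosylate | Cc1ccc(cc1)S(=O)(=O)OC[C@@]1(O)CO[C@H](c2ccc(OCc3ccccc3)c(OC)c2)[C@H]1CO
F4 | step 4 | spiro-epoxide | C1O[C@@]12CO[C@H](c3ccc(OCc4ccccc4)c(OC)c3)[C@H]2CO
F5 | step 4 | aryl Grignard reagent | COc1cc([Mg]Br)ccc1OCc1ccccc1
F6 | step 4 | O,O'-dibenzylolivil | COc1cc(C[C@@]2(O)CO[C@H](c3ccc(OCc4ccccc4)c(OC)c3)[C@H]2CO)ccc1OCc1ccccc1
F7 | step 4 | O,O'-dibenzylolivil 9-acetate | COc1cc(C[C@@]2(O)CO[C@H](c3ccc(OCc4ccccc4)c(OC)c3)[C@H]2COC(C)=O)ccc1OCc1ccccc1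
F8 | step 7 | bis-phenol diacetate | COc1cc(C(OC(C)=O)[C@@]2(O)CO[C@H](c3ccc(O)c(OC)c3)[C@H]2COC(C)=O)ccc1O
F9 | step 7 | p-quinone methide | COC1=CC(=C[C@@]2(O)CO[C@H](c3ccc(O)c(OC)c3)[C@H]2COC(C)=O)C=CC1=O
F0 | step 3 | none | none
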